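Amounts first: each reaction of substrate with partner uses one of each and gives one intermediate, so what north, south-east, west or north-west makes this way stays at or below the partner charge of 3.50 mM.

| setting | Monday's | Sunday's | north | south-east | west | north-west |
|---|---|---|---|---|---|---|
| substrate | 2.5 mM | 2.5 mM | 2.5 mM | 5.0 mM | 10 mM | 20 mM |
| partner | 2.3 mM | 7 mM | 3.50 mM | 3.50 mM | 3.50 mM | 3.50 mM |
| remark | run made earlier | run made earlier |  |  |  |  |
| time |  |  | 2.5 min | 2.5 min | 2.5 min | 2.5 min |

| run | time / s | intermediate / % | target / % | substrate / % |
|---|---|---|---|---|
| Monday's | 10.0 | 10.6 | 2.9 | 84.8 |
| Monday's | 12.0 | 11.2 | 3.8 | 82.1 |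
| Monday's | 20.0 | 12.2 | 7.0 | 73.7 |
| Monday's | 25.0 | 14.1 | 8.4 | 69.1 |
| Monday's | 30.0 | 14.0 | 10.1 | 65.4 |
| Sunday's | 10.0 | 26.4 | 7.5 | 59.7 |
| Sunday's | 12.0 | 28.2 | 9.1 | 54.4 |
| Sunday's | 20.0 | 29.1 | 16.0 | 37.7 |
| Sunday's | 30.0 | 27.4 | 23.3 | 24.5 |

(scatter of a reading: 0.3 percentage points)

- percent here means substrate units held: one side product counts as two
- steps that have been proposed: substrate + partner -> intermediate + released group; intermediate <-> target; intermediate <-> isomer of the product; intermediate -> decomposed reagent; substrate + target -> side product
- "hardly changes" means that all values lie within two and a half points (for a concentration: within two and a half percent of the largest)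

* [intermediate] at the end for north, south-east, west, north-west, in this order
* the shape of the row from first to last (falls all the way / rises all the way / falls, then rises / rises, then falls / hardly changes)

At the board I start with the pace of that first step. Sunday's substrate stands at 59.7 % after 10.0 s. The logarithm of that fall, divided by the time and by the mean partner present, reads as a pace constant of 0.00794 mM⁻¹ s⁻¹. Monday's last reading gives 0.00758 mM⁻¹ s⁻¹ the same way.

For the first step the crossing lies where the substrate charge equals the partner charge, because there the limiting reagent changes hands: north stands below it and south-east above it. Well above the crossing the partner decays in a roughly pseudo-first-order way, and I call its half-life the partner clock: ln(2) divided by the pace constant and by the excess of substrate over partner. For west the partner clock is 13.4 s, far shorter than the asked time.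

Two chemists now dispute the row. The first says intermediate follows supply. The rate law worked through gives 2.22 mM made in north, below the partner charge, so in this chemist's view the row rises and then lies flat once the clock is short. The second points to the proposed step of substrate with target, whose rate, if the step runs, goes with the substrate present. Intermediate is tied to target, so with feeding over early and more substrate standing by, the row should fall. I side with the second and expect a peak just above the crossing, though I put no number on the fall.

The forecast, nearer the first chemist, gives 0.43 mM, 0.58 mM, 0.57 mM and 0.52 mM, rises, then falls, with “a plateau near 0.58 mM”.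

The flask gives 0.372 mM, 0.489 mM, 0.346 mM and 0.199 mM, which rises, then falls, turning at a substrate charge of 4.7 mM, above the crossing; the first chemist's rise stands from north to south-east, where the released group goes from 2.18 mM to 3.26 mM.

    substrate + partner → intermediate + released group (k = 7.91 M⁻¹ s⁻¹)
    intermediate ⇌ target (K = 1.32, k = 0.0500 s⁻¹)
    intermediate ⇌ isomer of the product (K = 2.26, k = 0.0292 s⁻¹)
    intermediate → decomposed reagent (k = 0.00724 s⁻¹)
    substrate + target → side product (k = 1.93 M⁻¹ s⁻¹)

West holds 21.0 % as side product at the end. Reckoned by the clock, 0.0434 % of the partner charge stands in west at the end, where the flask holds 0.0569 %. In north-west the clock is 5.29 s, which reckons 0.00540 % of the charge after 1.25 min, and north-west then holds 0.00681 %.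

(The readings are calculated for substances that don't exist; noise was put on by code.)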